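**Plan**

- Ring numbering: O1, C2 (OMe), C3 (Me), C4 (C=O), C5 (Me), C6 (11-acetoxyundecyl). The retrosynthesis cuts the O–CH3 bond on the C2 oxygen first, then C4–C5 and O1–C2 of the ring together, then the Si–O/C–H pair of an enol silane, then the acyl–vinyl bond.
- Enabling feature: O1–C6(chain)=C5(Me) is the enol of an ethyl ketone whose carbonyl carbon carries the chain, and C2–C3(Me)–C4 is a methylmalonyl unit, so the ring is a ketone enol plus a C3 diacid.
- Forward: 12-hydroxydodecanoic acid is acetylated, converted to the acid chloride, vinylated (Stille acylation) and 1,4-hydrosilylated to a regiodefined enol silane. The only ring forms in the annulation with methylmalonyl dichloride, and O-methylation at the C2 oxygen finishes the route.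
- Stereochemistry: the target has none. The only stereo element on the way is the Z enol silane geometry, set by the hydrosilylation and erased when the ring forms.

Key step: step 6

Remark: the target contains no stereocentre and no stereogenic double bond, so "single enantiomer" is taken to mean the one achiral compound drawn.

**Route**

Step 1
Reactants: 1 hydroxy acid (12-hydroxydodecanoic acid)
Product: 2 acetoxy acid (12-acetoxydodecanoic acid)
Conditions: Ac2O (1.5 equiv), pyridine, DMAP (cat.), CH2Cl2, 0 °C → rt; dilute aq. HCl work-up
Reagents that add atoms: acetic anhydride, CC(=O)OC(C)=O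
Why: DMAP-catalysed O-acetylation (nucleophilic acyl transfer) of the primary alcohol should be clean, and the carboxyl group is recovered as the free acid after the acidic aqueous work-up.

Step 2
Reactants: 2 acetoxy acid (12-acetoxydodecanoic acid)
Product: 3 acid chloride (12-acetoxydodecanoyl chloride)
Conditions: (COCl)2 (1.3 equiv), DMF (cat.), CH2Cl2, 0 °C → rt; concentrate, use crude
Reagents that add atoms: oxalyl chloride, ClC(=O)C(=O)Cl
Why: Acid chloride formation through the chloroiminium (Vilsmeier) species from oxalyl chloride and DMF runs cold and neutral, leaves the acetate untouched and gives only gaseous by-products.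

Step 3
Reactants: 3 acid chloride (12-acetoxydodecanoyl chloride); 4 tributyl(vinyl)stannane
Product: 5 vinyl ketone (12-oxotetradec-13-en-1-yl acetate)
Conditions: BnPdCl(PPh3)2 (1 mol %), BHT (trace), CHCl3, 65 °C
Reagents that add atoms: none
Why: Stille acylation (Pd-catalysed ketone synthesis from an acid chloride and an organostannane) proceeds by oxidative addition of the C(O)–Cl bond, preferential transfer of vinyl from tin and reductive elimination, with no reagent nucleophilic enough to attack the acetate.

Step 4
Reactants: 5 vinyl ketone (12-oxotetradec-13-en-1-yl acetate); 6 triethylsilane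
Product: 7 enol silane ((Z)-12-(triethylsilyloxy)tetradec-12-en-1-yl acetate)
Conditions: RhCl(PPh3)3 (1 mol %), Et3SiH (1.1 equiv), benzene, 50 °C; filter through Florisil, use directly
Reagents that add atoms: none
Why: Rh(I)-catalysed 1,4-hydrosilylation of an enone with a monohydrosilane puts silicon on the carbonyl oxygen and hydrogen on the terminal carbon, so the enol double bond can only lie between C12 and C13, and reaction through the s-cis enone should give the Z isomer.

Step 5
Reactants: 8 methylmalonic acid
Product: 9 methylmalonyl dichloride (2-methylpropanedioyl dichloride)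
Conditions: SOCl2 (3 equiv), DMF (cat.), 50 °C; distil under reduced pressure
Reagents that add atoms: thionyl chloride, O=S(Cl)Cl
Why: Conversion of a malonic acid to its dichloride with thionyl chloride via the acyl chlorosulfites is standard, and distillation gives base-free reagent for immediate use.

Step 6
Reactants: 7 enol silane ((Z)-12-(triethylsilyloxy)tetradec-12-en-1-yl acetate); 9 methylmalonyl dichloride
Product: 12 hydroxypyranone (11-(4-hydroxy-3,5-dimethyl-2-oxo-2H-pyran-6-yl)undecyl acetate), via chlorocarbonyl(methyl)ketene 10 (not isolated), via diketo acid chloride 11 (not isolated)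
Conditions: 9 (1.2 equiv), Et2O, −78 °C → rt, no added base
Reagents that add atoms: none
Why: Dichloride 9 loses HCl to ketene 10, whose ketene carbon is attacked by the nucleophilic C13 of enol silane 7 (C4–C5 bond), chloride taking the silyl group to leave diketo acid chloride 11. The enol oxygen of the chain-bearing ketone of 11 then adds to the acid chloride carbon and expels chloride (O1–C2 bond) in a 6-exo-trig acyl substitution, and enolisation gives the 4-hydroxy-2-pyranone 12. The closest known reaction type is the pyranone synthesis from malonyl dichlorides or (chlorocarbonyl)ketenes and ketone silyl enol ethers. No stereocentre is created, because both sp3 carbons of 11 end as sp2 ring carbons. The step needs control of which α-carbon of the ketone becomes C5 and of carbon versus oxygen acylation; the first is fixed by the position of the enol double bond in 7 and the second by the carbon nucleophilicity of a neutral silyl enol ether, while the acetate is inert because neither base nor strong Lewis acid is present.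

Step 7
Reactants: 12 hydroxypyranone (11-(4-hydroxy-3,5-dimethyl-2-oxo-2H-pyran-6-yl)undecyl acetate)
Product: 14 target (11-(6-methoxy-3,5-dimethyl-4-oxo-4H-pyran-2-yl)undecyl acetate), via hydroxymethoxypyrylium triflate 13 (not isolated)
Conditions: MeOTf (1.5–2 equiv), CH2Cl2, 0 °C → rt; then sat. aq. NaHCO3
Reagents that add atoms: methyl trifluoromethanesulfonate, COS(=O)(=O)C(F)(F)F
Why: Regioselective O-methylation of a 4-hydroxy-2-pyranone by a hard methyl sulfonate should occur at the most basic oxygen of the neutral pyranone, the C2 lactone carbonyl, giving pyrylium salt 13, which loses the hydroxyl proton on bicarbonate work-up to give the 2-methoxy-4-pyranone, while the acetate carbonyl is too weak a nucleophile to compete.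

**Compound list**

1 | 12-hydroxydodecanoic acid | OCCCCCCCCCCCC(=O)O | starting material
2 | 12-acetoxydodecanoic acid | CC(=O)OCCCCCCCCCCCC(=O)O | intermediate
3 | 12-acetoxydodecanoyl chloride | CC(=O)OCCCCCCCCCCCC(Cl)=O | intermediate
4 | tributyl(vinyl)stannane | C=C[Sn](CCCC)(CCCC)CCCC | starting material
5 | 12-oxotetradec-13-en-1-yl acetate | CC(=O)OCCCCCCCCCCCC(=O)C=C | intermediate
6 | triethylsilane | CC[SiH](CC)CC | starting material
7 | (Z)-12-(triethylsilyloxy)tetradec-12-en-1-yl acetate | C/C=C(\O[Si](CC)(CC)CC)CCCCCCCCCCCOC(C)=O | intermediate
8 | methylmalonic acid | CC(C(=O)O)C(=O)O | starting material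
9 | methylmalonyl dichloride | CC(C(Cl)=O)C(Cl)=O | intermediate
10 | chlorocarbonyl(methyl)ketene (not isolated) | CC(=C=O)C(Cl)=O | intermediate
11 | 16-acetoxy-2,4-dimethyl-3,5-dioxohexadecanoyl chloride (not isolated; keto form, mixture of stereoisomers at C2 and C4, both lost in 12) | CC(=O)OCCCCCCCCCCCC(=O)C(C)C(=O)C(C)C(Cl)=O | intermediate
12 | 11-(4-hydroxy-3,5-dimethyl-2-oxo-2H-pyran-6-yl)undecyl acetate | CC(=O)OCCCCCCCCCCCc1oc(=O)c(C)c(O)c1C | intermediate
13 | 6-(11-acetoxyundecyl)-4-hydroxy-2-methoxy-3,5-dimethylpyrylium triflate (not isolated) | COc1[o+]c(CCCCCCCCCCCOC(C)=O)c(C)c(O)c1C.[O-]S(=O)(=O)C(F)(F)F | intermediate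
14 | 11-(6-methoxy-3,5-dimethyl-4-oxo-4H-pyran-2-yl)undecyl acetate | COc1oc(CCCCCCCCCCCOC(C)=O)c(C)c(=O)c1C | target

**Count**

Total steps: 7. Longest linear sequence: 6 (steps 1, 2, 3, 4, 6, 7); step 5 is a one-step side branch.

**Steps most likely to fail**

Step 6. The HCl released when the ketene forms may protonate the enol silane and strip the silyl group faster than C-acylation occurs, or the ketene may oligomerise, so that material drains to the parent ethyl ketone. The fallback builds the same ring from an acyclic keto ester and sets out from acid chloride 3. The dianion of ethyl 2-methyl-3-oxopentanoate (NaH, then n-BuLi, THF, 0 °C) would be acylated at its terminal carbon by 3 at −78 °C to give ethyl 16-acetoxy-2,4-dimethyl-3,5-dioxohexadecanoate F1. Heating F1 with DBU in toluene should close the lactone with loss of ethanol and return to the route at hydroxypyranone 12.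

Step 7. Alkylation may divide between the two exocyclic ring oxygens if the 2-hydroxy-4-pyranone tautomer or traces of the pyranone anion take part, which would erode the regioselectivity. The fallback blocks the C4 oxygen first and sets out from hydroxypyranone 12. Silylation (TBSCl, imidazole, DMF) would give 11-[4-(tert-butyldimethylsilyloxy)-3,5-dimethyl-2-oxo-2H-pyran-6-yl]undecyl acetate F2, in which the lactone carbonyl is the only oxygen left to alkylate. MeOTf in CH2Cl2 should then give 6-(11-acetoxyundecyl)-4-(tert-butyldimethylsilyloxy)-2-methoxy-3,5-dimethylpyrylium triflate F3. Aqueous bicarbonate removes silicon from oxygen far faster than methyl and brings the sequence back to the route at target 14.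

Step 3. The vinyl ketone may polymerise under the warm coupling conditions, and the acylpalladium intermediate may decarbonylate before the slow transfer of vinyl from tin. The fallback avoids palladium and tin and sets out from acid chloride 3. Friedel–Crafts-type acylation of ethylene (AlCl3 in excess to allow for the acetate, CH2Cl2, 0 °C) would give the β-chloro ketone 14-chloro-12-oxotetradecyl acetate F4. Dehydrochlorination with Et3N in Et2O at rt, just before use, returns to the route at vinyl ketone 5.

**Further compounds**

F1 | step 6 | ethyl 16-acetoxy-2,4-dimethyl-3,5-dioxohexadecanoate | CCOC(=O)C(C)C(=O)C(C)C(=O)CCCCCCCCCCCOC(C)=O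
F2 | step 7 | 11-[4-(tert-butyldimethylsilyloxy)-3,5-dimethyl-2-oxo-2H-pyran-6-yl]undecyl acetate | CC(=O)OCCCCCCCCCCCc1oc(=O)c(C)c(O[Si](C)(C)C(C)(C)C)c1C
F3 | step 7 | 6-(11-acetoxyundecyl)-4-(tert-butyldimethylsilyloxy)-2-methoxy-3,5-dimethylpyrylium triflate | COc1[o+]c(CCCCCCCCCCCOC(C)=O)c(C)c(O[Si](C)(C)C(C)(C)C)c1C.[O-]S(=O)(=O)C(F)(F)F
F4 | step 3 | 14-chloro-12-oxotetradecyl acetate | CC(=O)OCCCCCCCCCCCC(=O)CCCl
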